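The readings come from a simulation with constants of no real substance; noise was put on by code.

- In a one-step world, starting material pairs up to target and nothing else, so the share of target among products, the selectivity, stands at 100% in any vessel. The one thing left to work out is how much starting material remains.

| flask | starting material | remark | time |
|---|---|---|---|
| epsilon | 0.050 M | run made earlier |  |
| zeta | 0.10 M | run made earlier |  |
| violet | 0.050 M | a single well-mixed tank run continuously and read at steady state, 75.0 h in it on average |  |
| ochre | 0.050 M | a single well-mixed tank run continuously and read at steady state, 25 h in it on average |  |
| teal | 0.050 M | everything together in a closed stirred flask, run for 25 h | 25 h |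

| run | time / h | target / % | isomer of the product / % |
|---|---|---|---|
| epsilon | 6.00 | 32 | 0 |
| epsilon | 12.0 | 44 | 6 |
| epsilon | 20.0 | 47 | 6 |
| epsilon | 25.0 | 54 | 8 |
| zeta | 2.00 | 24 | 0 |
| zeta | 4.00 | 39 | 1 |
| zeta | 6.00 | 48 | 1 |
| zeta | 8.00 | 53 | 0 |

(scatter of a reading: 2 percentage points)

- percent here means starting material units held: one target or isomer of the product counts as two
- percent here means starting material units held: one side product counts as three
- the stated concentrations are those of everything mixed, before any reaction; amounts are the same in each set-up
- the numbers in the tables scatter with a standard deviation of 2 percentage points
- the earlier runs were made in a closed, stirred flask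

- order of the set-ups by the share of target in all that became target or isomer of the product or side product, at the outlet or at the end, highest first (violet / ochre / teal)
- share of target in all that became target or isomer of the product or side product, at the outlet or at the end, violet
- share of target in all that became target or isomer of the product or side product, at the outlet or at the end, ochre
- share of target in all that became target or isomer of the product or side product, at the outlet or at the end, teal

- Define t_d, the dimerisation time, as the hours in which one second-order step halves the starting material at 0.050 M. The first epsilon reading gives t_d = 12.7 h, and the first zeta reading, scaled to that charge, gives 12.7 h.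
- In a closed flask, the fraction left is 1/(1 + t/t_d), with t/t_d the Damköhler number, so teal keeps 33.8%.
- In a tank with mean hold τ, the fraction left a obeys 1 − a = (τ/t_d)a². Matching teal therefore takes τ = t(1 + t/t_d) = 74.0 h, close to violet's 75.0 h, and violet keeps 33.6%.
- My reckoning for teal: the gap between converted and read product suggests 4.23% side product, a reading within the scatter. Losses per target, L, are then 0.226, and the share is 81.5%.
- Violet has two extremes. If losses follow conversion, it matches teal at 81.5%. If they grow with hours, L scales by 3.00 and the share falls to 59.6%. My estimate for violet lies between these two values.
- The forecast gives teal > ochre > violet: violet 54% (44% to 65%), ochre 76% (67% to 84%), teal 80% (72% to 88%). It sees side product as “a late shortfall of about 5%”. Its violet value is lower than my range, and its teal value differs from my 81.5%.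

    2 starting material → target (k = 0.850 /M/h)
    target ⇌ isomer of the product (K = 0.170, k = 0.0150 /h)
    starting material + target → side product (k = 0.280 /M/h)

- Violet gives 61.0%, teal 76.3% and ochre 73.1%, in the order teal > ochre > violet. Violet holds 20.6% side product, more than teal's 9.53%, while starting material stands at 31.2% in violet and 30.4% in teal, against 33.6% and 33.8% from t_d. On ochre, t_d gives 50.3% left, and the ochre tank holds 0.0240 M, which is 48.0% of its charge.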